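The bicyclo[3.2.1]oct-3-ene-2,8-dione is opened through its cyclopentanone ring C1–C8–C5–C6–C7. The C8 carbonyl and C5 come from a β-keto ester; C1, C7 and C6 come from an acyclic γ-chloro ketone carrying both C6/C7 aryl groups. In one flask the C7 4-hydroxyphenyl group, once unmasked, closes onto C6 to a spirocyclopropyl dienone, the keto ester enolate reopens it at C6 (C5–C6), and Dieckmann closure joins C1 to C8. The step exploits the C7-aryl/C6 vicinal pair and the 1,3-dicarbonyl relation of C2 and C8 about C1. A bridging aldol condensation (C3–C4) and demethylation follow.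

Key step: step 6

Remark: locants C1–C8 are those of the bicyclo[3.2.1]oct-3-ene-2,8-dione core (C1 between the two carbonyls, C4 styryl-bearing, C6 bearing the 3,5-dioxygenated aryl, C7 the 4-oxygenated aryl, C8 the bridging carbonyl); compounds 1, 3 and 7 are taken as commercial.

Step 1
Reactants: 1 (E)-4-(4-hydroxyphenyl)but-3-en-2-one
Product: 2 4-[(E)-3-oxobut-1-enyl]phenyl acetate
Conditions: Ac2O, pyridine, DMAP (cat.), CH2Cl2, 0 °C to rt
Reagents that add atoms: acetic anhydride CC(=O)OC(C)=O
Why: O-Acetylation of the phenol (nucleophilic acyl substitution), which keeps the enone electrophilic for step 2 and makes the aryl group a poor neighbouring group until the acetate is removed in step 6.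

Step 2
Reactants: 2 4-[(E)-3-oxobut-1-enyl]phenyl acetate; 3 3,5-dimethoxybenzaldehyde
Product: 4 rac-4-[1-(3,5-dimethoxyphenyl)-1,4-dioxopentan-2-yl]phenyl acetate
Conditions: 3-benzyl-5-(2-hydroxyethyl)-4-methylthiazolium chloride (20 mol%), Et3N, DMF, 70 °C
Reagents that add atoms: none
Why: Stetter reaction, in which the carbene-bound acyl anion equivalent of 3 adds to the β-carbon of enone 2 to give the 1,4-diketone; its benzylic stereocentre forms racemic and is set in step 3.

Step 3
Reactants: 4 rac-4-[1-(3,5-dimethoxyphenyl)-1,4-dioxopentan-2-yl]phenyl acetate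
Product: 5 (4S,5S)-4-(4-acetoxyphenyl)-5-(3,5-dimethoxyphenyl)-5-hydroxypentan-2-one
Conditions: RuCl[(S,S)-TsDPEN](p-cymene) (2 mol%), HCO2H/Et3N (2:5), DMF, 45 °C
Reagents that add atoms: none
Why: Noyori asymmetric transfer hydrogenation under dynamic kinetic resolution, in which only the aryl ketone is reduced, the catalyst sets the (5S) carbinol, and the enolisable C4 centre should be funnelled to (4S) because that enantiomer reacts on its Felkin–Anh face (hydride anti to the C4 aryl group).

Step 4
Reactants: 5 (4S,5S)-4-(4-acetoxyphenyl)-5-(3,5-dimethoxyphenyl)-5-hydroxypentan-2-one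
Product: 6 (4S,5R)-4-(4-acetoxyphenyl)-5-chloro-5-(3,5-dimethoxyphenyl)pentan-2-one
Conditions: PPh3, N-chlorosuccinimide, THF, −20 to 0 °C
Reagents that add atoms: N-chlorosuccinimide O=C1CCC(=O)N1Cl
Why: Appel-type chlorination in which chloride displaces the alkoxyphosphonium group by SN2 with inversion at C5, ionisation being disfavoured by the meta-dimethoxy aryl group and by the electron-poor, non-participating acetoxyphenyl group.

Step 5
Reactants: 7 (E)-3-(4-methoxyphenyl)prop-2-enoic acid
Product: 9 methyl (E)-5-(4-methoxyphenyl)-3-oxopent-4-enoate, via acyl imidazolide 8 (not isolated)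
Conditions: CDI, THF, rt; then KO2CCH2CO2Me, MgCl2, Et3N, 50 °C; aq. HCl
Reagents that add atoms: potassium methyl malonate COC(=O)CC(=O)[O-].[K+]
Why: Decarboxylative Claisen condensation of the magnesium malonate enolate with the acyl imidazolide, a standard two-carbon extension of an acid to a β-keto ester that leaves the E alkene untouched.

Step 6
Reactants: 6 (4S,5R)-4-(4-acetoxyphenyl)-5-chloro-5-(3,5-dimethoxyphenyl)pentan-2-one; 9 methyl (E)-5-(4-methoxyphenyl)-3-oxopent-4-enoate
Product: 13 (2S,3S,4S,5S)-2-acetyl-4-(3,5-dimethoxyphenyl)-3-(4-hydroxyphenyl)-5-[(E)-3-(4-methoxyphenyl)prop-2-enoyl]cyclopentan-1-one, via free phenol chloride 10 (not isolated), via spirocyclopropyl dienone 11 (not isolated), via C-alkylated keto ester 12 (not isolated)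
Conditions: 9 (2 equiv), Cs2CO3, MeOH (1.5 equiv), DMF, 0 °C to rt; then NaOMe, MeOH, 50 °C; AcOH
Reagents that add atoms: none
Why: Carbonate and methanol remove the acetate, and the phenoxide of 10 displaces the benzylic chloride through its para carbon (Ar1-3 participation, inversion) to give the trans spirocyclopropyl dienone 11; the soft caesium enolate of 9 then opens this activated cyclopropane at its benzylic carbon with a second inversion and rearomatisation, so the future C5–C6 bond forms with net retention and the two aryl groups end trans. Sodium methoxide then drives a Dieckmann condensation in which the methylene carbon α to the methyl ketone (future C1) attacks the ester carbonyl (future C8). The closest known reaction types are aryl-assisted alkylation through spiro[2.5]octa-4,7-dien-6-ones and the homo-Michael/Dieckmann cyclopentanone annulation of activated cyclopropanes with malonate-type enolates. Ring closures: the transient cyclopropane forms by 3-exo-tet attack, and the cyclopentanone by 5-exo-trig attack of an exocyclic (enolexo) enolate, the seven-membered alternative from the methyl terminus not being competitive. Stereocontrol: C3 of 13 is carried from 6, C4 is set by the double inversion, and C2 and C5 are enolisable and should settle trans to their neighbours. The step needs opening at the benzylic rather than the alkyl-substituted cyclopropane carbon and C- rather than O-alkylation, which benzylic activation by the 3,5-dimethoxyphenyl group and the soft, stabilised enolate used in excess should secure.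

Step 7
Reactants: 13 (2S,3S,4S,5S)-2-acetyl-4-(3,5-dimethoxyphenyl)-3-(4-hydroxyphenyl)-5-[(E)-3-(4-methoxyphenyl)prop-2-enoyl]cyclopentan-1-one
Product: 15 (1R,5S,6S,7S)-6-(3,5-dimethoxyphenyl)-7-(4-hydroxyphenyl)-4-[(E)-2-(4-methoxyphenyl)ethenyl]bicyclo[3.2.1]oct-3-ene-2,8-dione, via bridged aldol 14 (not isolated)
Conditions: p-TsOH·H2O (20 mol%), toluene, 90 °C, Dean–Stark
Reagents that add atoms: none
Why: Intramolecular aldol condensation in which, after enol-mediated epimerisation of the acetyl-bearing carbon, the methyl ketone enol adds to the cinnamoyl carbonyl (6-(enolexo)-exo-trig) and water is lost toward C3 only (C5 is a bridgehead); closure is expected on the face that puts the flat C2 carbonyl, not the congested new C4 centre, next to an endo aryl group, which fixes C1 as R with the 4-hydroxyphenyl group endo.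

Step 8
Reactants: 15 (1R,5S,6S,7S)-6-(3,5-dimethoxyphenyl)-7-(4-hydroxyphenyl)-4-[(E)-2-(4-methoxyphenyl)ethenyl]bicyclo[3.2.1]oct-3-ene-2,8-dione
Product: 16 (1R,5S,6S,7S)-6-(3,5-dihydroxyphenyl)-7-(4-hydroxyphenyl)-4-[(E)-2-(4-hydroxyphenyl)ethenyl]bicyclo[3.2.1]oct-3-ene-2,8-dione
Conditions: BBr3, CH2Cl2, −78 to 0 °C; MeOH; aq. NaHCO3
Reagents that add atoms: none
Why: Lewis acid-mediated cleavage of the three aryl methyl ethers (bromide attack on the O-methyl group of the boron-complexed ether), which cannot disturb the four stereocentres because both bridgeheads are non-enolisable.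

Compound list
1 | (E)-4-(4-hydroxyphenyl)but-3-en-2-one | CC(=O)/C=C/c1ccc(O)cc1 | starting material
2 | 4-[(E)-3-oxobut-1-enyl]phenyl acetate | CC(=O)/C=C/c1ccc(OC(C)=O)cc1 | intermediate
3 | 3,5-dimethoxybenzaldehyde | COc1cc(C=O)cc(OC)c1 | starting material
4 | rac-4-[1-(3,5-dimethoxyphenyl)-1,4-dioxopentan-2-yl]phenyl acetate | CC(=O)CC(c1ccc(OC(C)=O)cc1)C(=O)c1cc(OC)cc(OC)c1 | intermediate
5 | (4S,5S)-4-(4-acetoxyphenyl)-5-(3,5-dimethoxyphenyl)-5-hydroxypentan-2-one | CC(=O)C[C@@H](c1ccc(OC(C)=O)cc1)[C@H](O)c1cc(OC)cc(OC)c1 | intermediate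
6 | (4S,5R)-4-(4-acetoxyphenyl)-5-chloro-5-(3,5-dimethoxyphenyl)pentan-2-one | CC(=O)C[C@@H](c1ccc(OC(C)=O)cc1)[C@@H](Cl)c1cc(OC)cc(OC)c1 | intermediate
7 | (E)-3-(4-methoxyphenyl)prop-2-enoic acid | COc1ccc(/C=C/C(=O)O)cc1 | starting material
8 | (E)-1-(imidazol-1-yl)-3-(4-methoxyphenyl)prop-2-en-1-one (acyl imidazolide) | COc1ccc(/C=C/C(=O)n2ccnc2)cc1 | intermediate (not isolated)
9 | methyl (E)-5-(4-methoxyphenyl)-3-oxopent-4-enoate | COC(=O)CC(=O)/C=C/c1ccc(OC)cc1 | intermediate
10 | (4S,5R)-5-chloro-5-(3,5-dimethoxyphenyl)-4-(4-hydroxyphenyl)pentan-2-one (present as its phenoxide) | CC(=O)C[C@@H](c1ccc(O)cc1)[C@@H](Cl)c1cc(OC)cc(OC)c1 | intermediate (not isolated)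
11 | trans-1-(3,5-dimethoxyphenyl)-2-(2-oxopropyl)spiro[2.5]octa-4,7-dien-6-one | CC(=O)C[C@@H]1[C@@H](c2cc(OC)cc(OC)c2)C12C=CC(=O)C=C2 | intermediate (not isolated)
12 | methyl (E)-2-[(1S,2R)-1-(3,5-dimethoxyphenyl)-2-(4-hydroxyphenyl)-4-oxopentyl]-5-(4-methoxyphenyl)-3-oxopent-4-enoate (both C2 epimers) | COC(=O)C(C(=O)/C=C/c1ccc(OC)cc1)[C@@H](c1cc(OC)cc(OC)c1)[C@@H](CC(C)=O)c1ccc(O)cc1 | intermediate (not isolated)
13 | (2S,3S,4S,5S)-2-acetyl-4-(3,5-dimethoxyphenyl)-3-(4-hydroxyphenyl)-5-[(E)-3-(4-methoxyphenyl)prop-2-enoyl]cyclopentan-1-one (drawn as the all-trans triketo tautomer; C2 and C5 enolise) | CC(=O)[C@H]1C(=O)[C@H](C(=O)/C=C/c2ccc(OC)cc2)[C@@H](c2cc(OC)cc(OC)c2)[C@@H]1c1ccc(O)cc1 | intermediate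
14 | (1R,5S,6S,7S)-6-(3,5-dimethoxyphenyl)-4-hydroxy-7-(4-hydroxyphenyl)-4-[(E)-2-(4-methoxyphenyl)ethenyl]bicyclo[3.2.1]octane-2,8-dione (C4 configuration not controlled) | O=C1CC(O)(/C=C/c2ccc(OC)cc2)[C@H]2C(=O)[C@@H]1[C@@H](c1ccc(O)cc1)[C@@H]2c1cc(OC)cc(OC)c1 | intermediate (not isolated)
15 | (1R,5S,6S,7S)-6-(3,5-dimethoxyphenyl)-7-(4-hydroxyphenyl)-4-[(E)-2-(4-methoxyphenyl)ethenyl]bicyclo[3.2.1]oct-3-ene-2,8-dione (6-aryl exo, 7-aryl endo) | O=C1C=C(/C=C/c2ccc(OC)cc2)[C@H]2C(=O)[C@@H]1[C@@H](c1ccc(O)cc1)[C@@H]2c1cc(OC)cc(OC)c1 | intermediate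
16 | (1R,5S,6S,7S)-6-(3,5-dihydroxyphenyl)-7-(4-hydroxyphenyl)-4-[(E)-2-(4-hydroxyphenyl)ethenyl]bicyclo[3.2.1]oct-3-ene-2,8-dione | O=C1C=C(/C=C/c2ccc(O)cc2)[C@H]2C(=O)[C@@H]1[C@@H](c1ccc(O)cc1)[C@@H]2c1cc(O)cc(O)c1 | target

Total step count: 8. Longest linear sequence: 7 steps (steps 1, 2, 3, 4, 6, 7 and 8); step 5 is the side branch.

Steps most likely to fail

Step 6. The spirocyclopropyl dienone may be intercepted by methanol or by phenoxide oxygen, or collapse by elimination to a stilbene, before the enolate opens it. The Dieckmann closure may also stall because the alkylated keto ester sits as its unreactive enolate. The fallback sets out from 5 and avoids aryl participation altogether: MsCl and Et3N should give (4S,5S)-4-(4-acetoxyphenyl)-5-(3,5-dimethoxyphenyl)-5-(methanesulfonyloxy)pentan-2-one F1 with retention. The caesium enolate of 9 in DMF then displaces the sulfonate directly by SN2 with a single inversion, the acetoxyphenyl group remaining a spectator, to give methyl (E)-2-[(1S,2R)-2-(4-acetoxyphenyl)-1-(3,5-dimethoxyphenyl)-4-oxopentyl]-5-(4-methoxyphenyl)-3-oxopent-4-enoate F2. NaOMe in MeOH added to the same flask removes the acetate and closes the ring, so both bonds are still formed in one flask. The fallback comes back to the route at 13.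

Step 7. Bridging may occur on the wrong face, placing the 3,5-dimethoxyphenyl group endo, or the doubly enolised triketone may not present a free cinnamoyl carbonyl, so that only slow decomposition is seen. The fallback sets out from 13 and pre-forms the nucleophile: TMSOTf and Et3N should convert the acetyl/ring-ketone unit into its 1,3-bis(trimethylsilyloxy)diene and silylate the phenol, giving the tris(trimethylsilyl) derivative F3. TiCl4 in CH2Cl2 at −78 °C then triggers an intramolecular Mukaiyama aldol addition of the terminal methylene carbon to the cinnamoyl ketone, and acidic work-up eliminates and desilylates. The fallback comes back to the route at 15.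

Step 3. Epimerisation of the α-aryl ketone may be slower than reduction, so that the process degenerates into a kinetic resolution and unreacted (R)-ketone or the (4R,5S) alcohol accumulates. The fallback sets out from 2 and 3 and sets C4 in the carbon–carbon bond-forming step: an enantioselective Stetter reaction with a chiral aminoindanol-derived triazolium carbene precursor should give (S)-4-[1-(3,5-dimethoxyphenyl)-1,4-dioxopentan-2-yl]phenyl acetate F4. This is reduced with the same ruthenium catalyst, now matched and without need for epimerisation. The fallback comes back to the route at 5.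

Further compounds
F1 | step 6 | (4S,5S)-4-(4-acetoxyphenyl)-5-(3,5-dimethoxyphenyl)-5-(methanesulfonyloxy)pentan-2-one | CC(=O)C[C@@H](c1ccc(OC(C)=O)cc1)[C@H](OS(C)(=O)=O)c1cc(OC)cc(OC)c1
F2 | step 6 | methyl (E)-2-[(1S,2R)-2-(4-acetoxyphenyl)-1-(3,5-dimethoxyphenyl)-4-oxopentyl]-5-(4-methoxyphenyl)-3-oxopent-4-enoate | COC(=O)C(C(=O)/C=C/c1ccc(OC)cc1)[C@@H](c1cc(OC)cc(OC)c1)[C@@H](CC(C)=O)c1ccc(OC(C)=O)cc1
F3 | step 7 | tris(trimethylsilyl) derivative of 13 (1,3-bis(trimethylsilyloxy)diene of the acetyl/ring-ketone unit, aryl trimethylsilyl ether) | C=C(O[Si](C)(C)C)C1=C(O[Si](C)(C)C)[C@H](C(=O)/C=C/c2ccc(OC)cc2)[C@@H](c2cc(OC)cc(OC)c2)[C@@H]1c1ccc(O[Si](C)(C)C)cc1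
F4 | step 3 | (S)-4-[1-(3,5-dimethoxyphenyl)-1,4-dioxopentan-2-yl]phenyl acetate | CC(=O)C[C@@H](c1ccc(OC(C)=O)cc1)C(=O)c1cc(OC)cc(OC)c1
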